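**Retrosynthetic overview**

- The side-chain oxirane comes last, by Shi epoxidation of a prenyl alkene; before it, the two ring esters are put on an epoxy-diol made by hydroxyl-directed epoxidation of the ring alkene.
- The side chain is built on a ring-bound 2-substituted acrolein: catalytic asymmetric allylation sets the carbinol, then angeloylation and cross-metathesis to the prenyl group.
- The acrolein comes from a ring–CH2–CHO unit (α-methylenation), itself made by a Ueno–Stork radical cyclisation of a bromoacetal tethered to the distal oxygen of a cyclohexadiene cis-diol; the tether forces the new C–C bond cis to both oxygens.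
- The cis-diol comes from toluene by whole-cell toluene dioxygenase oxidation, which sets the first two stereocentres.
- Ring order: the carbocycle is toluene's own ring; temporary tetrahydrofuran acetal (step 6) and dioxolane (step 7); ring oxirane (step 15); side-chain oxirane (step 17).

Assumption: the SMILES is read as three (Z)-2-methylbut-2-enoate (angelate) esters, with the side chain, both ring esters and the ring epoxide all on one face of the ring (1R,3R,4S,5S,6R core; side-chain carbinol S, oxirane R).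

**Route**

Step 1
Reactants: 1 toluene; 2 dioxygen
Product: 3 (1S,2R)-3-methylcyclohexa-3,5-diene-1,2-diol
Conditions: resting cells of E. coli JM109(pDTG601) expressing toluene dioxygenase (a Rieske non-heme iron arene dioxygenase), IPTG-induced, glycerol as electron donor, air, phosphate buffer pH 7.2, 30 °C; EtOAc extraction
Reagents that add atoms: dioxygen, O=O
Why: Enzymatic arene cis-dihydroxylation adds both oxygens of O2 to one face of the 2,3-bond of toluene, setting both carbinol centres (1S,2R) in >98% ee.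

Step 2
Reactants: 3 cis-diol; 4 tert-butyl(chloro)dimethylsilane
Product: 5 distal mono-TBS ether, (1R,6S)-6-{[tert-butyl(dimethyl)silyl]oxy}-2-methylcyclohexa-2,4-dien-1-ol
Conditions: TBSCl (1.05 equiv), imidazole (2 equiv), DMF, −20 °C
Reagents that add atoms: tert-butyl(chloro)dimethylsilane, CC(C)(C)[Si](C)(C)Cl
Why: Regioselective silylation takes the less hindered hydroxyl, the one remote from the methyl-bearing alkene carbon; no stereocentre is touched.

Step 3
Reactants: 5 mono-TBS ether; 6 2-methoxypropene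
Product: 7 TBS/2-methoxypropan-2-yl bis-ether
Conditions: 2-methoxypropene (3 equiv), PPTS (2 mol%), CH2Cl2, 0 °C; Et3N quench
Reagents that add atoms: 2-methoxypropene, COC(C)=C
Why: Acid-catalysed acetalisation (addition of the alcohol to the enol ether) masks the proximal hydroxyl as an achiral, base-stable mixed ketal under conditions the diene tolerates.

Step 4
Reactants: 7 bis-ether
Product: 8 (1S,6R)-6-[(2-methoxypropan-2-yl)oxy]-5-methylcyclohexa-2,4-dien-1-ol
Conditions: TBAF (1.1 equiv), THF, 0 °C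
Reagents that add atoms: none
Why: Fluoride-mediated desilylation frees only the distal hydroxyl, since the ketal is inert to fluoride.

Step 5
Reactants: 8 dienol; 9 ethyl vinyl ether; 10 N-bromosuccinimide
Product: 11 bromoacetal, (5S,6R)-5-(2-bromo-1-ethoxyethoxy)-6-[(2-methoxypropan-2-yl)oxy]-1-methylcyclohexa-1,3-diene (both acetal epimers)
Conditions: ethyl vinyl ether (5 equiv), NBS (1.2 equiv), 2,6-lutidine (0.2 equiv), CH2Cl2, −78 → −30 °C
Reagents that add atoms: ethyl vinyl ether, C=COCC; N-bromosuccinimide, BrN1C(=O)CCC1=O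
Why: Haloacetalisation (first half of the Ueno–Stork sequence): the bromonium-activated vinyl ether is captured by the free alcohol; the acetal epimers converge in step 7.

Step 6
Reactants: 11 bromoacetal
Product: 12 bicyclic acetal, (3aR,7R,7aS)-2-ethoxy-7-[(2-methoxypropan-2-yl)oxy]-6-methyl-2,3,3a,4,7,7a-hexahydro-1-benzofuran (both C-2 epimers)
Conditions: Bu3SnH (1.3 equiv, syringe pump, 4 h), AIBN (10 mol%), PhH (0.01 M), 80 °C
Reagents that add atoms: none
Why: Ueno–Stork 5-exo-trig radical cyclisation: the oxygen-tethered radical can reach the neighbouring diene terminus only from its own face, so C-3a forms cis to both oxygens, and Bu3SnH quenches the allyl radical at its less hindered secondary end, leaving the trisubstituted alkene.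

Step 7
Reactants: 12 bicyclic acetal; 13 methanol; 14 2,2-dimethoxypropane
Product: 15 (3aS,4R,7aR)-4-(2,2-dimethoxyethyl)-2,2,7-trimethyl-3a,4,5,7a-tetrahydro-1,3-benzodioxole
Conditions: 2,2-dimethoxypropane (solvent), MeOH (5 equiv), CSA (10 mol%), rt, 12 h; Et3N quench
Reagents that add atoms: methanol, CO; 2,2-dimethoxypropane, COC(C)(C)OC
Why: Acid-catalysed transacetalisation: methanolysis removes the ketal and opens the cyclic acetal, and trapping of the freed cis-diol as its acetonide drives the ring opening; the acetal stereocentre is erased.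

Step 8
Reactants: 15 dimethyl acetal; 16 water
Product: 17 2-[(3aS,4R,7aR)-2,2,7-trimethyl-3a,4,5,7a-tetrahydro-1,3-benzodioxol-4-yl]acetaldehyde
Conditions: PPTS (20 mol%), acetone/H2O (10:1), 50 °C
Reagents that add atoms: water, O
Why: Selective acetal hydrolysis: the acyclic dimethyl acetal is far more labile than the cis-fused dioxolane, which acetone as solvent keeps closed.

Step 9
Reactants: 17 aldehyde; 18 formaldehyde
Product: 19 2-[(3aS,4R,7aR)-2,2,7-trimethyl-3a,4,5,7a-tetrahydro-1,3-benzodioxol-4-yl]prop-2-enal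
Conditions: 37% aq. CH2O (1.5 equiv), pyrrolidine (10 mol%), propionic acid (10 mol%), i-PrOH, 45 °C
Reagents that add atoms: formaldehyde, C=O
Why: Organocatalytic Mannich condensation–elimination (α-methylenation of an aldehyde); the ring stereocentre is β to the carbonyl and cannot epimerise.

Step 10
Reactants: 19 enal; 20 allyltributylstannane
Product: 22 (3S)-2-[(3aS,4R,7aR)-2,2,7-trimethyl-3a,4,5,7a-tetrahydro-1,3-benzodioxol-4-yl]hexa-1,5-dien-3-ol, via tributylstannyl ether 21 (not isolated)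
Conditions: Ti(OiPr)4 (10 mol%), (S)-BINOL (20 mol%), 4 Å MS, CH2Cl2; allylSnBu3 (1.5 equiv), −20 °C, 60 h; aq. NaHCO3 work-up
Reagents that add atoms: allyltributylstannane, C=CC[Sn](CCCC)(CCCC)CCCC
Why: Keck asymmetric allylation: the Ti–BINOLate complex activates the enal and delivers allyl to one carbonyl face under catalyst control, giving the (3S)-carbinol as with other aldehydes whose substituent outranks allyl.

Step 11
Reactants: 23 angelic acid, (2Z)-2-methylbut-2-enoic acid; 24 2,4,6-trichlorobenzoyl chloride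
Product: 25 (2Z)-2-methylbut-2-enoic 2,4,6-trichlorobenzoic anhydride
Conditions: Et3N (1.0 equiv), PhMe, rt, 2 h; Et3N·HCl filtered off, filtrate concentrated and used at once
Reagents that add atoms: 2,4,6-trichlorobenzoyl chloride, O=C(Cl)c1c(Cl)cc(Cl)cc1Cl
Why: Yamaguchi-type mixed-anhydride formation activates the acid under conditions that do not isomerise the (Z)-alkene.

Step 12
Reactants: 22 homoallylic alcohol; 25 mixed anhydride
Product: 26 (3S)-2-[(3aS,4R,7aR)-2,2,7-trimethyl-3a,4,5,7a-tetrahydro-1,3-benzodioxol-4-yl]hexa-1,5-dien-3-yl (2Z)-2-methylbut-2-enoate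
Conditions: 25 (3 equiv), Et3N (3 equiv), PhMe, 80 °C, 12 h, no DMAP
Reagents that add atoms: mixed anhydride 25, C/C=C(/C)C(=O)OC(=O)c1c(Cl)cc(Cl)cc1Cl
Why: Yamaguchi-type esterification at the unhindered aliphatic carbonyl of the anhydride, run without DMAP so the angelate does not isomerise to the tiglate; the carbinol configuration is retained.

Step 13
Reactants: 26 angelate; 27 2-methylbut-2-ene
Product: 28 (3S)-6-methyl-2-[(3aS,4R,7aR)-2,2,7-trimethyl-3a,4,5,7a-tetrahydro-1,3-benzodioxol-4-yl]hepta-1,5-dien-3-yl (2Z)-2-methylbut-2-enoate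
Conditions: 2-methylbut-2-ene (50 equiv), second-generation Grubbs catalyst (H2IMes)(PCy3)Cl2Ru=CHPh (5 mol%), CH2Cl2, 40 °C
Reagents that add atoms: 2-methylbut-2-ene, CC=C(C)C
Why: Olefin cross-metathesis: only the monosubstituted alkene enters the cycle and is capped as the prenyl group; the trisubstituted, 1,1-disubstituted and enoate alkenes are inert.

Step 14
Reactants: 28 acetonide; 16 water
Product: 29 (3S)-2-[(1R,5R,6S)-5,6-dihydroxy-4-methylcyclohex-3-en-1-yl]-6-methylhepta-1,5-dien-3-yl (2Z)-2-methylbut-2-enoate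
Conditions: AcOH/H2O (4:1), 45 °C
Reagents that add atoms: none
Why: Acid-catalysed acetonide hydrolysis releases the cis-diol without touching the ester or the alkenes.

Step 15
Reactants: 29 diol; 30 tert-butyl hydroperoxide
Product: 31 (3S)-2-[(1R,3R,4S,5S,6S)-4,5-dihydroxy-6-methyl-7-oxabicyclo[4.1.0]heptan-3-yl]-6-methylhepta-1,5-dien-3-yl (2Z)-2-methylbut-2-enoate
Conditions: VO(acac)2 (10 mol%), t-BuOOH (1.2 equiv, decane), CH2Cl2, 0 °C → rt
Reagents that add atoms: tert-butyl hydroperoxide, CC(C)(C)OO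
Why: Hydroxyl-directed (Sharpless–Michaelson) epoxidation: the vanadium alkoxide of the allylic hydroxyl delivers oxygen to its own face, giving the epoxide cis to both hydroxyls, and the allylic trisubstituted ring alkene reacts far faster than the other alkenes.

Step 16
Reactants: 31 epoxy-diol; 25 mixed anhydride
Product: 32 (1R,3R,4S,5S,6R)-6-methyl-3-{(3S)-6-methyl-3-{[(2Z)-2-methylbut-2-enoyl]oxy}hepta-1,5-dien-2-yl}-7-oxabicyclo[4.1.0]heptane-4,5-diyl bis[(2Z)-2-methylbut-2-enoate]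
Conditions: 25 (6 equiv), Et3N (6 equiv), PhMe, 85 °C, 36 h, no DMAP
Reagents that add atoms: mixed anhydride 25, C/C=C(/C)C(=O)OC(=O)c1c(Cl)cc(Cl)cc1Cl
Why: Double Yamaguchi-type esterification without DMAP; the hydroxyl is cis to the epoxide, so no Payne rearrangement can compete.

Step 17
Reactants: 32 triangelate; 33 potassium peroxymonosulfate
Product: 34 target, (1R,3R,4S,5S,6R)-3-{(3S)-4-[(2R)-3,3-dimethyloxiran-2-yl]-3-{[(2Z)-2-methylbut-2-enoyl]oxy}but-1-en-2-yl}-6-methyl-7-oxabicyclo[4.1.0]heptane-4,5-diyl bis[(2Z)-2-methylbut-2-enoate]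
Conditions: Shi ketone (D-fructose-derived, 30 mol%), KHSO5 (as Oxone, 2KHSO5·KHSO4·K2SO4, 1.5 equiv), K2CO3, Bu4NHSO4 (5 mol%), MeCN/CH2(OMe)2 (1:2), aq. Na2B4O7/Na2EDTA buffer (pH 10.5), 0 °C, 2 h
Reagents that add atoms: potassium peroxymonosulfate, [K+].[O-]S(=O)(=O)OO
Why: Shi asymmetric epoxidation: the chiral dioxirane attacks the electron-rich trisubstituted alkene through a spiro transition state to give the (R)-oxirane, while the allylic-ester 1,1-disubstituted alkene and the enoates are too electron-poor to compete.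

**Compound list**

1 | toluene | Cc1ccccc1 | starting material
2 | dioxygen | O=O | starting material
3 | (1S,2R)-3-methylcyclohexa-3,5-diene-1,2-diol | C1=CC=C(C)[C@@H](O)[C@H]1O | intermediate
4 | tert-butyl(chloro)dimethylsilane | CC(C)(C)[Si](C)(C)Cl | starting material
5 | (1R,6S)-6-{[tert-butyl(dimethyl)silyl]oxy}-2-methylcyclohexa-2,4-dien-1-ol | C1=CC=C(C)[C@@H](O)[C@H]1O[Si](C)(C)C(C)(C)C | intermediate
6 | 2-methoxypropene | COC(C)=C | starting material
7 | tert-butyl({(1S,6R)-6-[(2-methoxypropan-2-yl)oxy]-5-methylcyclohexa-2,4-dien-1-yl}oxy)dimethylsilane | C1=CC=C(C)[C@@H](OC(C)(C)OC)[C@H]1O[Si](C)(C)C(C)(C)C | intermediate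
8 | (1S,6R)-6-[(2-methoxypropan-2-yl)oxy]-5-methylcyclohexa-2,4-dien-1-ol | C1=CC=C(C)[C@@H](OC(C)(C)OC)[C@H]1O | intermediate
9 | ethyl vinyl ether | C=COCC | starting material
10 | N-bromosuccinimide | BrN1C(=O)CCC1=O | starting material
11 | (5S,6R)-5-(2-bromo-1-ethoxyethoxy)-6-[(2-methoxypropan-2-yl)oxy]-1-methylcyclohexa-1,3-diene (acetal epimers) | C1=CC=C(C)[C@@H](OC(C)(C)OC)[C@H]1OC(CBr)OCC | intermediate
12 | (3aR,7R,7aS)-2-ethoxy-7-[(2-methoxypropan-2-yl)oxy]-6-methyl-2,3,3a,4,7,7a-hexahydro-1-benzofuran (C-2 epimers) | CCOC1C[C@H]2CC=C(C)[C@@H](OC(C)(C)OC)[C@H]2O1 | intermediate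
13 | methanol | CO | starting material
14 | 2,2-dimethoxypropane | COC(C)(C)OC | starting material
15 | (3aS,4R,7aR)-4-(2,2-dimethoxyethyl)-2,2,7-trimethyl-3a,4,5,7a-tetrahydro-1,3-benzodioxole | COC(OC)C[C@H]1CC=C(C)[C@@H]2[C@H]1OC(C)(C)O2 | intermediate
16 | water | O | starting material
17 | 2-[(3aS,4R,7aR)-2,2,7-trimethyl-3a,4,5,7a-tetrahydro-1,3-benzodioxol-4-yl]acetaldehyde | O=CC[C@H]1CC=C(C)[C@@H]2[C@H]1OC(C)(C)O2 | intermediate
18 | formaldehyde | C=O | starting material
19 | 2-[(3aS,4R,7aR)-2,2,7-trimethyl-3a,4,5,7a-tetrahydro-1,3-benzodioxol-4-yl]prop-2-enal | C=C(C=O)[C@H]1CC=C(C)[C@@H]2[C@H]1OC(C)(C)O2 | intermediate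
20 | allyltributylstannane | C=CC[Sn](CCCC)(CCCC)CCCC | starting material
21 | tributyl{[(3S)-2-[(3aS,4R,7aR)-2,2,7-trimethyl-3a,4,5,7a-tetrahydro-1,3-benzodioxol-4-yl]hexa-1,5-dien-3-yl]oxy}stannane (tributylstannyl ether) | C=C([C@H](CC=C)O[Sn](CCCC)(CCCC)CCCC)[C@H]1CC=C(C)[C@@H]2[C@H]1OC(C)(C)O2 | intermediate
22 | (3S)-2-[(3aS,4R,7aR)-2,2,7-trimethyl-3a,4,5,7a-tetrahydro-1,3-benzodioxol-4-yl]hexa-1,5-dien-3-ol | C=C([C@H](CC=C)O)[C@H]1CC=C(C)[C@@H]2[C@H]1OC(C)(C)O2 | intermediate
23 | angelic acid, (2Z)-2-methylbut-2-enoic acid | C/C=C(/C)C(=O)O | starting material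
24 | 2,4,6-trichlorobenzoyl chloride | O=C(Cl)c1c(Cl)cc(Cl)cc1Cl | starting material
25 | (2Z)-2-methylbut-2-enoic 2,4,6-trichlorobenzoic anhydride | C/C=C(/C)C(=O)OC(=O)c1c(Cl)cc(Cl)cc1Cl | intermediate
26 | (3S)-2-[(3aS,4R,7aR)-2,2,7-trimethyl-3a,4,5,7a-tetrahydro-1,3-benzodioxol-4-yl]hexa-1,5-dien-3-yl (2Z)-2-methylbut-2-enoate | C=C([C@H](CC=C)OC(=O)/C(C)=C\C)[C@H]1CC=C(C)[C@@H]2[C@H]1OC(C)(C)O2 | intermediate
27 | 2-methylbut-2-ene | CC=C(C)C | starting material
28 | (3S)-6-methyl-2-[(3aS,4R,7aR)-2,2,7-trimethyl-3a,4,5,7a-tetrahydro-1,3-benzodioxol-4-yl]hepta-1,5-dien-3-yl (2Z)-2-methylbut-2-enoate | C=C([C@H](CC=C(C)C)OC(=O)/C(C)=C\C)[C@H]1CC=C(C)[C@@H]2[C@H]1OC(C)(C)O2 | intermediate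
29 | (3S)-2-[(1R,5R,6S)-5,6-dihydroxy-4-methylcyclohex-3-en-1-yl]-6-methylhepta-1,5-dien-3-yl (2Z)-2-methylbut-2-enoate | C=C([C@H](CC=C(C)C)OC(=O)/C(C)=C\C)[C@H]1CC=C(C)[C@@H](O)[C@H]1O | intermediate
30 | tert-butyl hydroperoxide | CC(C)(C)OO | starting material
31 | (3S)-2-[(1R,3R,4S,5S,6S)-4,5-dihydroxy-6-methyl-7-oxabicyclo[4.1.0]heptan-3-yl]-6-methylhepta-1,5-dien-3-yl (2Z)-2-methylbut-2-enoate | C=C([C@H](CC=C(C)C)OC(=O)/C(C)=C\C)[C@H]1C[C@H]2O[C@@]2(C)[C@@H](O)[C@H]1O | intermediate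
32 | (1R,3R,4S,5S,6R)-6-methyl-3-{(3S)-6-methyl-3-{[(2Z)-2-methylbut-2-enoyl]oxy}hepta-1,5-dien-2-yl}-7-oxabicyclo[4.1.0]heptane-4,5-diyl bis[(2Z)-2-methylbut-2-enoate] | C=C([C@H](CC=C(C)C)OC(=O)/C(C)=C\C)[C@H]1C[C@H]2O[C@@]2(C)[C@@H](OC(=O)/C(C)=C\C)[C@H]1OC(=O)/C(C)=C\C | intermediate
33 | potassium peroxymonosulfate | [K+].[O-]S(=O)(=O)OO | starting material
34 | (1R,3R,4S,5S,6R)-3-{(3S)-4-[(2R)-3,3-dimethyloxiran-2-yl]-3-{[(2Z)-2-methylbut-2-enoyl]oxy}but-1-en-2-yl}-6-methyl-7-oxabicyclo[4.1.0]heptane-4,5-diyl bis[(2Z)-2-methylbut-2-enoate] | C=C([C@H](C[C@H]1OC1(C)C)OC(=O)/C(C)=C\C)[C@H]1C[C@H]2O[C@@]2(C)[C@@H](OC(=O)/C(C)=C\C)[C@H]1OC(=O)/C(C)=C\C | target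

**Step count and risks**

Total steps: 17. Longest linear sequence: 16 (steps 1–10 and 12–17; step 11 is a one-step side branch).

The three steps most likely to fail:

Step 16 (double angeloylation of the hindered cis-epoxy-diol; slow acylation or Z→E isomerisation). Fallback: set out from 31 and build the (Z)-enoates on the oxygen instead of transferring them. Both hydroxyls are esterified with 2-[bis(2,2,2-trifluoroethoxy)phosphoryl]propanoic acid (DCC, DMAP, CH2Cl2) to give the bis(phosphonopropanoate) of 31 F6. A Still–Gennari olefination with acetaldehyde (KHMDS, 18-crown-6, THF, −78 °C) then makes both (Z)-2-methylbut-2-enoates and returns to the route at 32.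

Step 10 (catalytic allylation of a hindered α-branched enal; low rate or low selectivity). Fallback: set out from 19 and fix the carbinol by reduction instead of addition. AllylMgBr (THF, −78 °C) gives 2-[(3aS,4R,7aR)-2,2,7-trimethyl-3a,4,5,7a-tetrahydro-1,3-benzodioxol-4-yl]hexa-1,5-dien-3-ol as both C-3 epimers F4. Dess–Martin periodinane/NaHCO3 gives 2-[(3aS,4R,7aR)-2,2,7-trimethyl-3a,4,5,7a-tetrahydro-1,3-benzodioxol-4-yl]hexa-1,5-dien-3-one F5, used cold and at once. Corey–Bakshi–Shibata reduction with the (R)-methyl oxazaborolidine and catecholborane (PhMe, −78 °C; the 2-substituted vinyl group is the large group) gives the (3S)-alcohol and returns to the route at 22.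

Step 7 (the one-pot acetal interchange may stop at the cyclic methyl acetal). Fallback: set out from 12 and open the ring irreversibly with sulfur. AcOH/H2O/THF at rt gives the lactol (3aR,7R,7aS)-6-methyl-2,3,3a,4,7,7a-hexahydro-1-benzofuran-2,7-diol F1. Propane-1,3-dithiol and BF3·OEt2 (CH2Cl2, −20 °C) give (1S,2R,6R)-6-(1,3-dithian-2-ylmethyl)-3-methylcyclohex-3-ene-1,2-diol F2. 2,2-Dimethoxypropane/PPTS gives (3aS,4R,7aR)-4-(1,3-dithian-2-ylmethyl)-2,2,7-trimethyl-3a,4,5,7a-tetrahydro-1,3-benzodioxole F3. MeI/CaCO3 in aqueous MeCN unmasks the aldehyde and returns to the route at 17.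

**Further compounds**

F1 | step 7 | (3aR,7R,7aS)-6-methyl-2,3,3a,4,7,7a-hexahydro-1-benzofuran-2,7-diol (C-2 epimers) | OC1C[C@H]2CC=C(C)[C@@H](O)[C@H]2O1
F2 | step 7 | (1S,2R,6R)-6-(1,3-dithian-2-ylmethyl)-3-methylcyclohex-3-ene-1,2-diol | C1CSC(SC1)C[C@H]1CC=C(C)[C@@H](O)[C@H]1O
F3 | step 7 | (3aS,4R,7aR)-4-(1,3-dithian-2-ylmethyl)-2,2,7-trimethyl-3a,4,5,7a-tetrahydro-1,3-benzodioxole | C1CSC(SC1)C[C@H]1CC=C(C)[C@@H]2[C@H]1OC(C)(C)O2
F4 | step 10 | 2-[(3aS,4R,7aR)-2,2,7-trimethyl-3a,4,5,7a-tetrahydro-1,3-benzodioxol-4-yl]hexa-1,5-dien-3-ol (both C-3 epimers) | C=C(C(O)CC=C)[C@H]1CC=C(C)[C@@H]2[C@H]1OC(C)(C)O2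
F5 | step 10 | 2-[(3aS,4R,7aR)-2,2,7-trimethyl-3a,4,5,7a-tetrahydro-1,3-benzodioxol-4-yl]hexa-1,5-dien-3-one | C=C(C(=O)CC=C)[C@H]1CC=C(C)[C@@H]2[C@H]1OC(C)(C)O2
F6 | step 16 | bis(phosphonopropanoate) of 31: both ring hydroxyls carry 2-[bis(2,2,2-trifluoroethoxy)phosphoryl]propanoyl groups (phosphonate α-carbons unassigned) | C=C([C@H](CC=C(C)C)OC(=O)/C(C)=C\C)[C@H]1C[C@H]2O[C@@]2(C)[C@@H](OC(=O)C(C)P(=O)(OCC(F)(F)F)OCC(F)(F)F)[C@H]1OC(=O)C(C)P(=O)(OCC(F)(F)F)OCC(F)(F)F
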